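## The problem

The target 31 is a germacranolide: a ten-membered carbocycle with two endocyclic Z trisubstituted alkenes (C1=C10 and C4=C5), trans-fused across C6–C7 to an α-methylene-γ-butyrolactone (C12 carbonyl, lactone oxygen on C6, exocyclic C11=C13). The medium ring has to be closed against transannular strain and an unfavourable entropy without loss of either Z geometry. Four contiguous stereocentres, C6 (R), C7 (R), C8 (S) and C9 (R), lie on one edge of the ring, and a fifth (R) sits in the 2-methylbutanoate. C6 and C7 can be set together by one aldol, but C7 steers additions to C8 only weakly and, by a Felkin-type analysis, towards the wrong face, so C8 and C9 need a control element of their own. Three oxygens must end up differentiated (free hydroxyl on C8, acetate on C9, primary ester on C14), with acetyl migration between O9 and O8 a standing danger. The methylene lactone is a Michael acceptor and must be the last carbon–carbon operation; the allylic esters at C9 and C14, the α-centre of the 2-methylbutanoate and any C8 carbonyl intermediate (β to the lactone oxygen on C6, hence prone to elimination) will not survive rough treatment. The enabling feature is that the C8 carbinol, the oxygen-bearing C9 and the Z C10=C1 alkene (C14 on C10, the C2 chain on C1) form exactly the product pattern of an α-substituted γ-alkoxyallylboronate adding to an aldehyde; because C1 and the C8 aldehyde are joined through C2–C7, that addition can close the ring.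

## Retrosynthesis

**31 ⇒ 22 (functional adjustments).** The C14–O acyl bond (acid 30), the C9–O acetyl bond and the C11=C13 bond are cut, leading back through 29, 28, 27, 26 and 23 to the ring-closure product 22. The methylene group is introduced only after ring closure, on the O8-silylated lactone 23, because no copper boryl species, borohydride or enolate upstream would tolerate a Michael acceptor. The PMB ether on O9 and the silyl ethers on O8 and O14 are orthogonal: DDQ frees O9 alone for acetylation (27 to 28), fluoride then frees O8 and O14 (29), and the primary allylic O14 is acylated in preference to the flanked secondary O8. The forward steps must give selective mono-acylation without acetyl migration.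

**22 ⇒ 20 (key cut, C8–C9).** Cutting C7–C8 or C9–C10 would explain neither the alkene nor the diol. Cutting C8–C9 accounts at once for the anti-diol, the Z C1=C10 alkene and the carbocycle, and leaves O8 free and O9 masked. The precursor 20 is a monocyclic trans-lactone aldehyde with a single stereocentre (C1, bearing boron) in place of C8 and C9. The forward reaction must cyclise faster than it oligomerises and must pass through the chair with the C2 chain axial.

**20 ⇒ 17 (C1–B bond, C9 enol ether, C8 oxidation level).** The enol ether on C9 is what is left of an acetal after SN2' borylation, so 20 is traced through alcohol 19 and imide 18 to the bis(PMB) allyl acetal 17. Copper-catalysed γ-borylation is the only route to an α-chiral γ-alkoxyallylboronate that tolerates a lactone; lithiated carbamates or Matteson homologation would need organolithium reagents. The oxazolidinone imide is carried as the latent C8 carbinol, so no protecting group is needed on O8 before ring closure and no free hydroxyl is present in the copper step. The forward steps must deliver face selection at C1, loss of PMB-oxide and not silyloxide, and the enol ether geometry with OPMB trans to C1.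

**17 ⇒ 10 + 13 + 16 (acetal C–O bonds, C1=C10).** The acetal is cut to enal 14 and silyl ether 16 (from 15); the C1=C10 bond of 14 is cut by cross-metathesis to the terminal alkene 10 and the 2-substituted acrolein 13 (from 11). Metathesis brings in C9, C10 and C14 in one step with the two oxygenated carbons already differentiated (CHO and CH2OTBS) and with the E geometry. Allylic oxidation of a prenyl end would functionalise only one of the two methyl groups. The forward step asks for cross-metathesis with an electron-poor 1,1-disubstituted alkene.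

**10 ⇒ 8 + 5 (C6–C7 and lactone C12–O).** A syn-aldol of the succinate imide 8 with the Z enal 5, followed by lactonisation of the aldolate onto the methyl ester, sets C6 and C7 under auxiliary control. The syn aldol relationship maps onto the trans-lactone. The precursors are an achiral aldehyde and an imide made in one step from 6 and 7. The forward step requires enolisation on the imide side only and no Z to E isomerisation of 5.

**5 ⇒ 1.** The Z alkene of neryl acetate 1 becomes C4=C5. The isopropylidene end is cleaved by ozone (2) and methylenated (3), and the acetate is exchanged for the aldehyde (4, then 5). The selectivity needed is ozonolysis of the electron-rich terminal alkene in the presence of the allylic-acetate alkene.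

## Roads not taken

**Alternative 1: Nozaki–Hiyama–Kishi closure at C5–C6 with lactonisation.** The cut is C5–C6 together with the lactone C–O bond. Forward, CrCl2 with catalytic NiCl2 turns the Z iodoalkene of the open-chain aldehyde ester A2 into an alkenylchromium species that adds to the C6 aldehyde, and the C6 alkoxide closes the lactone to give A1. Its merits are real: this type of macrocyclisation has the best precedent of the four for medium rings, the Z C4=C5 geometry is carried in stereospecifically, and the lactone forms in the same flask. Its weak points are that C7, C8 and C9 must all be assembled on an open chain beforehand, and that the new C6 centre is set during closure with only Felkin-type and macrocyclic bias to make it trans to C7. The aldehyde of A2 is also α-branched with a β-silyloxy group (epimerisation, elimination), and a large excess of divalent chromium is consumed. In ring-closure precedent this road is better than the chosen one. Against that, the chosen closure creates two stereocentres and the Z C1=C10 alkene under a reagent-directed chair mechanism, and the diol does not have to be made separately.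

**Alternative 2: [2,3]-Wittig contraction of a thirteen-membered diallylic ether.** The cut is C6–C7: the carbocycle is traced to the cyclic ether A4, whose O–C13 bond is exchanged for C6–C7. Forward, n-BuLi (two equivalents, one for the C14 hydroxyl) lithiates C6, and the sigmatropic shift gives A3 with the C6 carbinol and the C11=C13 methylene in place. A thirteen-membered ether closes more easily than a ten-membered carbocycle, the contraction is an established entry to germacrane rings, and the exocyclic methylene arrives for free; in these respects it is equal or better, and it would save the methylenation step. Its weak points are that C13 is as acidic as C6 (both allylic and α to oxygen), so the site of lithiation is not secured, and that the C6/C7 relationship depends on the envelope transition state of a macrocycle and on the C7=C11 geometry. A [1,2]-shift competes, the dioxolane of A3 must still be taken to the lactone, and the C8/C9 diol again has to be built first. The chosen plan offers a defined stereochemical model for the centres formed in the ring-closing step and needs no alkyllithium late in the route.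

**Alternative 3: Wharton–Grob fragmentation of an angular-methyl cis-decalin.** Here the cut adds a bond: C4–C9 is joined to give the decalin A6 (tertiary C9 alcohol, equatorial C5 mesylate, ring fusion at C4 and C9). Forward, KOtBu forms the C9 alkoxide, the C4–C9 bond breaks antiperiplanar to the C5–O bond, and the dienone A5 is released with the Z C4=C5 alkene. As a ring-forming event this is the most reliable of the four: no entropic price is paid and the alkene geometry is dictated by orbital alignment. The price is paid elsewhere. A6 needs six stereocentres, two of them fully substituted ring-fusion carbons. C9 emerges as a ketone conjugated to C1=C10 and next to the C8 stereocentre, which can epimerise under alkoxide. The 1,2-reduction of C9 would rely on macrocyclic conformation alone, and the lactone must survive KOtBu. The chosen plan has fewer steps and forms C8 and C9 directly at the right oxidation level and configuration.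

Key step: step 15

Remark: atom labels C1–C15 are those of the germacranolide numbering of 31 in every intermediate; the saturated lactones lack C13 and are named as 13-nor compounds; the descriptor of C7 changes between R and S with the group on O8 or C8 without any change in space.

Assumption: the ligand of step 12 is taken as whichever enantiomer delivers C1 (R) on the E acetal 17.

## Steps

Step 1
Reactants: 1 neryl acetate
Product: 2 (2Z)-3-methyl-6-oxohex-2-en-1-yl acetate
Conditions: O3, CH2Cl2, −78 °C (Sudan red end point); Me2S, −78 °C to rt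
Reagents that add atoms: ozone, [O-][O+]=O
Why: Ozonolysis with reductive work-up; the electron-rich terminal trisubstituted alkene reacts well before the alkene that is deactivated by the allylic acetate, so the Z alkene (later C4=C5) is kept.

Step 2
Reactants: 2 (2Z)-3-methyl-6-oxohex-2-en-1-yl acetate
Product: 3 (2Z)-3-methylhepta-2,6-dien-1-yl acetate
Conditions: Ph3PCH3Br, KN(SiMe3)2, THF, −78 to 0 °C
Reagents that add atoms: methyltriphenylphosphonium bromide, C[P+](c1ccccc1)(c1ccccc1)c1ccccc1.[Br-]
Why: Wittig methylenation; the aldehyde reacts with the ylide far faster than the acetate at low temperature, and partial loss of the acetate would be harmless since it is removed next.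

Step 3
Reactants: 3 (2Z)-3-methylhepta-2,6-dien-1-yl acetate
Product: 4 (2Z)-3-methylhepta-2,6-dien-1-ol
Conditions: K2CO3, MeOH, rt
Reagents that add atoms: none
Why: Base-catalysed transesterification of a primary acetate; neither alkene is affected.

Step 4
Reactants: 4 (2Z)-3-methylhepta-2,6-dien-1-ol
Product: 5 (2Z)-3-methylhepta-2,6-dienal
Conditions: TEMPO (10 mol%), PhI(OAc)2, CH2Cl2, rt
Reagents that add atoms: none
Why: Oxoammonium oxidation of an allylic alcohol; these conditions take neryl-type alcohols to the Z enals without Z to E isomerisation.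

Step 5
Reactants: 6 (4S)-4-benzyl-1,3-oxazolidin-2-one; 7 methyl 4-chloro-4-oxobutanoate
Product: 8 methyl 4-[(4S)-4-benzyl-2-oxo-1,3-oxazolidin-3-yl]-4-oxobutanoate
Conditions: n-BuLi, THF, −78 °C; then 7
Reagents that add atoms: none
Why: N-Acylation of the lithiated oxazolidinone by the acid chloride, which is far more electrophilic than the methyl ester.

Step 6
Reactants: 8 methyl 4-[(4S)-4-benzyl-2-oxo-1,3-oxazolidin-3-yl]-4-oxobutanoate; 5 (2Z)-3-methylhepta-2,6-dienal
Product: 10 (4S)-4-benzyl-3-{[(2R,3S)-2-[(1Z)-2-methylhexa-1,5-dien-1-yl]-5-oxooxolan-3-yl]carbonyl}-1,3-oxazolidin-2-one (trans-lactone imide), via boron aldolate 9 (not isolated)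
Conditions: Bu2BOTf, iPr2NEt, CH2Cl2, −78 to 0 °C; 5, −78 to 0 °C; pH 7 buffer, MeOH, H2O2, 0 °C
Reagents that add atoms: none
Why: Evans syn-aldol: the Z boron enolate formed on the imide side of 8 adds to 5 through a chair transition state with the benzyl group shielding one face, which sets C6 (R) and C7 together. The aldolate oxygen then closes the γ-lactone on the methyl ester, and the syn aldol relationship corresponds to the trans-lactone.

Step 7
Reactants: 11 2-methylidenepropane-1,3-diol
Product: 12 2-{[(tert-butyldimethylsilyl)oxy]methyl}prop-2-en-1-ol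
Conditions: NaH (1 equiv), THF, 0 °C; TBSCl
Reagents that add atoms: tert-butyldimethylsilyl chloride, CC(C)(C)[Si](C)(C)Cl
Why: Monosilylation of a symmetric diol through its sparingly soluble monosodium alkoxide.

Step 8
Reactants: 12 2-{[(tert-butyldimethylsilyl)oxy]methyl}prop-2-en-1-ol
Product: 13 2-{[(tert-butyldimethylsilyl)oxy]methyl}prop-2-enal
Conditions: MnO2, CH2Cl2, rt
Reagents that add atoms: none
Why: Selective oxidation of an allylic alcohol by MnO2; the enal is used soon after filtration.

Step 9
Reactants: 10 trans-lactone imide with terminal alkene; 13 2-{[(tert-butyldimethylsilyl)oxy]methyl}prop-2-enal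
Product: 14 (4S)-4-benzyl-3-{[(2R,3S)-2-[(1Z,5E)-7-[(tert-butyldimethylsilyl)oxy]-6-formyl-2-methylhepta-1,5-dien-1-yl]-5-oxooxolan-3-yl]carbonyl}-1,3-oxazolidin-2-one
Conditions: 13 (4 equiv), second-generation Hoveyda–Grubbs catalyst RuCl2(H2IMes)(=CH-C6H4-2-OiPr) (5 mol%), CH2Cl2, 40 °C
Reagents that add atoms: none
Why: Cross-metathesis of a terminal alkene with a 2-substituted acrolein, which gives the E enal (C2 trans to the formyl group) as the favoured isomer. The Z trisubstituted C4=C5 alkene is too hindered to take part, and a 1,5-diene cannot ring-close.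

Step 10
Reactants: 15 4-methoxybenzyl alcohol
Product: 16 [(4-methoxybenzyl)oxy]trimethylsilane
Conditions: TMSCl, Et3N, CH2Cl2, 0 °C
Reagents that add atoms: chlorotrimethylsilane, C[Si](C)(C)Cl
Why: Routine O-silylation; the silyl ether is the alkoxy donor for the next step.

Step 11
Reactants: 14 E enal; 16 [(4-methoxybenzyl)oxy]trimethylsilane
Product: 17 (4S)-4-benzyl-3-{[(2R,3S)-2-[(1Z,5E)-6-{bis[(4-methoxybenzyl)oxy]methyl}-7-[(tert-butyldimethylsilyl)oxy]-2-methylhepta-1,5-dien-1-yl]-5-oxooxolan-3-yl]carbonyl}-1,3-oxazolidin-2-one
Conditions: 16 (2.5 equiv), TMSOTf (10 mol%), CH2Cl2, −78 to −40 °C; pyridine quench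
Reagents that add atoms: none
Why: TMSOTf-catalysed acetalisation with an alkoxysilane (Noyori conditions) converts enals into acetals at low temperature without conjugate addition or alkene migration, hexamethyldisiloxane being the only by-product. The imide, lactone and TBS ether are inert to catalytic TMSOTf at this temperature.

Step 12
Reactants: 17 bis(PMB) allyl acetal
Product: 18 (4S)-4-benzyl-3-{[(2R,3S)-2-[(1Z,5R,6Z)-6-{[(tert-butyldimethylsilyl)oxy]methyl}-7-[(4-methoxybenzyl)oxy]-2-methyl-5-(4,4,5,5-tetramethyl-1,3,2-dioxaborolan-2-yl)hepta-1,6-dien-1-yl]-5-oxooxolan-3-yl]carbonyl}-1,3-oxazolidin-2-one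
Conditions: B2pin2 (1.5 equiv), CuCl (5 mol%), 1,2-bis(tert-butylmethylphosphino)benzene (5 mol%, the enantiomer that furnishes the C1 (R) boronate), KOtBu (10 mol%), THF, 0 °C
Reagents that add atoms: bis(pinacolato)diboron, CC1(C)OB(OC1(C)C)B1OC(C)(C)C(C)(C)O1
Why: Copper-catalysed enantioselective γ-borylation of an allyl acetal (SN2'): LCu–Bpin adds across C1=C10 with boron on C1, the ligand choosing the alkene face and so setting C1 (R), and β-elimination of PMB-oxide from C9 leaves the enol ether with OPMB turned away from the boron-bearing carbon. Acetal 17 is the open-chain counterpart of the cycloalkenyl acetals that undergo this reaction, and N-acyl oxazolidinones are compatible with copper boryl catalysis. The C4=C5 alkene is left alone because expelling the lactone oxygen would require boron on the fully substituted C4.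

Step 13
Reactants: 18 allylboronate imide
Product: 19 (4R,5R)-5-[(1Z,5R,6Z)-6-{[(tert-butyldimethylsilyl)oxy]methyl}-7-[(4-methoxybenzyl)oxy]-2-methyl-5-(4,4,5,5-tetramethyl-1,3,2-dioxaborolan-2-yl)hepta-1,6-dien-1-yl]-4-(hydroxymethyl)oxolan-2-one
Conditions: NaBH4, THF/H2O 4:1, 0 °C
Reagents that add atoms: none
Why: Reductive cleavage of an N-acyl oxazolidinone by NaBH4 in wet THF; the twisted imide carbonyl is far more electrophilic than the γ-lactone, and the transient aldehyde is reduced faster than it could cyclise. The pinacol boronate and the enol ether are stable to borohydride and mild base.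

Step 14
Reactants: 19 hydroxymethyl lactone allylboronate
Product: 20 (2R,3S)-2-[(1Z,5R,6Z)-6-{[(tert-butyldimethylsilyl)oxy]methyl}-7-[(4-methoxybenzyl)oxy]-2-methyl-5-(4,4,5,5-tetramethyl-1,3,2-dioxaborolan-2-yl)hepta-1,6-dien-1-yl]-5-oxooxolane-3-carbaldehyde
Conditions: Dess–Martin periodinane, NaHCO3, CH2Cl2, 0 °C; cold aq. Na2S2O3/NaHCO3; used crude
Reagents that add atoms: none
Why: Dess–Martin oxidation under buffered, non-basic conditions tolerates pinacol allylboronates and enol ethers. The short, cold work-up limits β-elimination of the lactone oxygen, and C7 stays in its more stable trans arrangement.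

Step 15
Reactants: 20 C8 aldehyde with the C1 pinacolboronate
Product: 22 (1(10)Z,4Z,6R,7R,8S,9R)-14-[(tert-butyldimethylsilyl)oxy]-8-hydroxy-9-[(4-methoxybenzyl)oxy]-13-norgermacra-1(10),4-dien-12,6-olide, via O8-pinacolboryl ether 21 (not isolated)
Conditions: PhMe (0.002 M), 25 to 60 °C; then aq. NaHCO3
Reagents that add atoms: none
Why: Proposed new method: the aldehyde oxygen binds boron and C9 adds to C8 through a six-membered Zimmerman–Traxler chair on the face of the allyl unit that carries boron, so that C8–C9 forms while the C1–B bond breaks and the alkene moves to C1=C10; the closest known reaction types are intramolecular allylborations of ω-formyl allylboronates that close five- to seven-membered rings and intermolecular additions of α-substituted γ-alkoxyallyl pinacolboronates to aldehydes, which give anti-1,2-diol monoethers with Z alkenes. The ten-membered ring closes in a 10-exo-trig sense at the aldehyde with all three allyl carbons (C1, C10, C9) inside the ring, the tether joining the α carbon and the carbonyl carbon, which are positions 1 and 4 of the chair. C9 (R) is controlled by the C1 (R) boronate centre, because the pinacol methyl groups and A1,2 strain with C14 force the C2 chain axial and so fix which face of the enol ether meets the aldehyde. C8 (S) follows from C7 lying equatorial on the chair, which with OPMB trans to C1 gives the anti relationship. The Z geometry of C1=C10 is the direct result of the axial C2 chain, and an axial/equatorial pair is also the arrangement that a six-atom tether containing the Z C4=C5 alkene can bridge. The step needs cyclisation to win over oligomerisation, which high dilution and the turn elements already present (trans-lactone, Z C4=C5) should secure. It also needs reagent control to overrule a Felkin-type preference of the α-branched aldehyde for the other C8 face, for which the α-substituted pinacol boronate is the strongest element available. Hydrolysis of the O–B bond on work-up leaves O8 free and O9 as its PMB ether, already differentiated.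

Step 16
Reactants: 22 ten-membered 8-hydroxy lactone
Product: 23 (1(10)Z,4Z,6R,7S,8S,9R)-8,14-bis[(tert-butyldimethylsilyl)oxy]-9-[(4-methoxybenzyl)oxy]-13-norgermacra-1(10),4-dien-12,6-olide
Conditions: TBSOTf, 2,6-lutidine, CH2Cl2, −78 to 0 °C
Reagents that add atoms: tert-butyldimethylsilyl trifluoromethanesulfonate, CC(C)(C)[Si](C)(C)OS(=O)(=O)C(F)(F)F
Why: Silylation of a hindered secondary alcohol with the silyl triflate; it removes the acidic proton before enolate chemistry and keeps O8 distinct from O9.

Step 17
Reactants: 23 bis-silyl lactone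
Product: 26 (1(10)Z,4Z,6R,7S,8S,9R)-8,14-bis[(tert-butyldimethylsilyl)oxy]-9-[(4-methoxybenzyl)oxy]germacra-1(10),4,11(13)-trien-12,6-olide, via Mannich base 24 (not isolated), via trimethylammonium iodide 25 (not isolated)
Conditions: LiN(iPr)2, THF, −78 °C; CH2=NMe2+ I−, −78 °C to rt; MeI, MeOH, rt; aq. NaHCO3, CH2Cl2, rt
Reagents that add atoms: N,N-dimethylmethylideneammonium iodide (Eschenmoser's salt), C=[N+](C)C.[I-]
Why: α-Methylenation by Mannich reaction of the lactone lithium enolate, N-methylation and Hofmann-type elimination. The C11 enolate has no β-leaving group and C7 is not touched, so the configuration of the Mannich base at C11 is irrelevant.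

Step 18
Reactants: 26 methylene lactone PMB ether
Product: 27 (1(10)Z,4Z,6R,7S,8S,9R)-8,14-bis[(tert-butyldimethylsilyl)oxy]-9-hydroxygermacra-1(10),4,11(13)-trien-12,6-olide
Conditions: DDQ, CH2Cl2/pH 7 buffer, 0 °C
Reagents that add atoms: none
Why: Oxidative cleavage of the PMB ether by benzylic hydride abstraction and hydrolysis of the oxocarbenium ion; the silyl ethers, the isolated alkenes and the methylene lactone are not attacked by a slight excess at 0 °C.

Step 19
Reactants: 27 9-hydroxy lactone
Product: 28 (1(10)Z,4Z,6R,7S,8S,9R)-9-acetoxy-8,14-bis[(tert-butyldimethylsilyl)oxy]germacra-1(10),4,11(13)-trien-12,6-olide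
Conditions: Ac2O, pyridine, DMAP (cat.), CH2Cl2, 0 °C to rt
Reagents that add atoms: acetic anhydride, CC(=O)OC(C)=O
Why: Nucleophile-catalysed acetylation of the only free hydroxyl.

Step 20
Reactants: 28 9-acetate bis-silyl ether
Product: 29 (1(10)Z,4Z,6R,7R,8S,9R)-9-acetoxy-8,14-dihydroxygermacra-1(10),4,11(13)-trien-12,6-olide
Conditions: HF·pyridine, pyridine, THF, 0 °C to rt
Reagents that add atoms: none
Why: Cleavage of both silyl ethers by buffered, weakly acidic fluoride, which avoids conjugate addition to the methylene lactone and base-induced acetyl migration from O9 to O8.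

Step 21
Reactants: 29 8,14-diol; 30 (2R)-2-methylbutanoic acid
Product: 31 (1(10)Z,4Z,6R,7R,8S,9R)-9-acetoxy-8-hydroxy-14-{[(2R)-2-methylbutanoyl]oxy}germacra-1(10),4,11(13)-trien-12,6-olide (CNP0005248.2)
Conditions: EDC·HCl, DMAP (cat.), CH2Cl2, −20 to 0 °C
Reagents that add atoms: none
Why: Steglich esterification; the primary allylic C14 hydroxyl reacts far faster than the secondary C8 hydroxyl, which is flanked by C7 and the C9 acetate. Low temperature and catalytic DMAP limit racemisation of the α-branched acid and acetyl migration.

## Compound list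

1 | neryl acetate, (2Z)-3,7-dimethylocta-2,6-dien-1-yl acetate | CC(C)=CCC/C(C)=C\COC(C)=O | starting material
2 | (2Z)-3-methyl-6-oxohex-2-en-1-yl acetate | O=CCC/C(C)=C\COC(C)=O | intermediate
3 | (2Z)-3-methylhepta-2,6-dien-1-yl acetate | C=CCC/C(C)=C\COC(C)=O | intermediate
4 | (2Z)-3-methylhepta-2,6-dien-1-ol | C=CCC/C(C)=C\CO | intermediate
5 | (2Z)-3-methylhepta-2,6-dienal | C=CCC/C(C)=C\C=O | intermediate
6 | (4S)-4-benzyl-1,3-oxazolidin-2-one | O=C1N[C@@H](Cc2ccccc2)CO1 | starting material
7 | methyl 4-chloro-4-oxobutanoate | COC(=O)CCC(Cl)=O | starting material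
8 | methyl 4-[(4S)-4-benzyl-2-oxo-1,3-oxazolidin-3-yl]-4-oxobutanoate | COC(=O)CCC(=O)N1[C@@H](Cc2ccccc2)COC1=O | intermediate
9 | methyl (3S,4R,5Z)-3-{[(4S)-4-benzyl-2-oxo-1,3-oxazolidin-3-yl]carbonyl}-4-[(dibutylboranyl)oxy]-6-methyldeca-5,9-dienoate (boron aldolate) | COC(=O)C[C@H](C(=O)N1[C@@H](Cc2ccccc2)COC1=O)[C@H](OB(CCCC)CCCC)/C=C(/C)CCC=C | intermediate (not isolated)
10 | (4S)-4-benzyl-3-{[(2R,3S)-2-[(1Z)-2-methylhexa-1,5-dien-1-yl]-5-oxooxolan-3-yl]carbonyl}-1,3-oxazolidin-2-one | C1C(=O)O[C@H](/C=C(/C)CCC=C)[C@H]1C(=O)N2[C@@H](Cc3ccccc3)COC2=O | intermediate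
11 | 2-methylidenepropane-1,3-diol | C=C(CO)CO | starting material
12 | 2-{[(tert-butyldimethylsilyl)oxy]methyl}prop-2-en-1-ol | C=C(CO)CO[Si](C)(C)C(C)(C)C | intermediate
13 | 2-{[(tert-butyldimethylsilyl)oxy]methyl}prop-2-enal | C=C(C=O)CO[Si](C)(C)C(C)(C)C | intermediate
14 | (4S)-4-benzyl-3-{[(2R,3S)-2-[(1Z,5E)-7-[(tert-butyldimethylsilyl)oxy]-6-formyl-2-methylhepta-1,5-dien-1-yl]-5-oxooxolan-3-yl]carbonyl}-1,3-oxazolidin-2-one | C1C(=O)O[C@H](/C=C(/C)CC/C=C(\CO[Si](C)(C)C(C)(C)C)C=O)[C@H]1C(=O)N2[C@@H](Cc3ccccc3)COC2=O | intermediate
15 | 4-methoxybenzyl alcohol | COc1ccc(CO)cc1 | starting material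
16 | [(4-methoxybenzyl)oxy]trimethylsilane | COc1ccc(CO[Si](C)(C)C)cc1 | intermediate
17 | (4S)-4-benzyl-3-{[(2R,3S)-2-[(1Z,5E)-6-{bis[(4-methoxybenzyl)oxy]methyl}-7-[(tert-butyldimethylsilyl)oxy]-2-methylhepta-1,5-dien-1-yl]-5-oxooxolan-3-yl]carbonyl}-1,3-oxazolidin-2-one | C1C(=O)O[C@H](/C=C(/C)CC/C=C(\CO[Si](C)(C)C(C)(C)C)C(OCc2ccc(OC)cc2)OCc2ccc(OC)cc2)[C@H]1C(=O)N3[C@@H](Cc4ccccc4)COC3=O | intermediate
18 | (4S)-4-benzyl-3-{[(2R,3S)-2-[(1Z,5R,6Z)-6-{[(tert-butyldimethylsilyl)oxy]methyl}-7-[(4-methoxybenzyl)oxy]-2-methyl-5-(4,4,5,5-tetramethyl-1,3,2-dioxaborolan-2-yl)hepta-1,6-dien-1-yl]-5-oxooxolan-3-yl]carbonyl}-1,3-oxazolidin-2-one | C1C(=O)O[C@H](/C=C(/C)CC[C@@H](B2OC(C)(C)C(C)(C)O2)/C(CO[Si](C)(C)C(C)(C)C)=C/OCc2ccc(OC)cc2)[C@H]1C(=O)N3[C@@H](Cc4ccccc4)COC3=O | intermediate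
19 | (4R,5R)-5-[(1Z,5R,6Z)-6-{[(tert-butyldimethylsilyl)oxy]methyl}-7-[(4-methoxybenzyl)oxy]-2-methyl-5-(4,4,5,5-tetramethyl-1,3,2-dioxaborolan-2-yl)hepta-1,6-dien-1-yl]-4-(hydroxymethyl)oxolan-2-one | C1C(=O)O[C@H](/C=C(/C)CC[C@@H](B2OC(C)(C)C(C)(C)O2)/C(CO[Si](C)(C)C(C)(C)C)=C/OCc2ccc(OC)cc2)[C@H]1CO | intermediate
20 | (2R,3S)-2-[(1Z,5R,6Z)-6-{[(tert-butyldimethylsilyl)oxy]methyl}-7-[(4-methoxybenzyl)oxy]-2-methyl-5-(4,4,5,5-tetramethyl-1,3,2-dioxaborolan-2-yl)hepta-1,6-dien-1-yl]-5-oxooxolane-3-carbaldehyde | C1C(=O)O[C@H](/C=C(/C)CC[C@@H](B2OC(C)(C)C(C)(C)O2)/C(CO[Si](C)(C)C(C)(C)C)=C/OCc2ccc(OC)cc2)[C@H]1C=O | intermediate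
21 | (1(10)Z,4Z,6R,7R,8S,9R)-14-[(tert-butyldimethylsilyl)oxy]-9-[(4-methoxybenzyl)oxy]-8-[(4,4,5,5-tetramethyl-1,3,2-dioxaborolan-2-yl)oxy]-13-norgermacra-1(10),4-dien-12,6-olide | C1C(=O)O[C@@H]2/C=C(/C)CC/C=C(/CO[Si](C)(C)C(C)(C)C)[C@@H](OCc3ccc(OC)cc3)[C@@H](OB3OC(C)(C)C(C)(C)O3)[C@@H]12 | intermediate (not isolated)
22 | (1(10)Z,4Z,6R,7R,8S,9R)-14-[(tert-butyldimethylsilyl)oxy]-8-hydroxy-9-[(4-methoxybenzyl)oxy]-13-norgermacra-1(10),4-dien-12,6-olide | C1C(=O)O[C@@H]2/C=C(/C)CC/C=C(/CO[Si](C)(C)C(C)(C)C)[C@@H](OCc3ccc(OC)cc3)[C@@H](O)[C@@H]12 | intermediate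
23 | (1(10)Z,4Z,6R,7S,8S,9R)-8,14-bis[(tert-butyldimethylsilyl)oxy]-9-[(4-methoxybenzyl)oxy]-13-norgermacra-1(10),4-dien-12,6-olide | C1C(=O)O[C@@H]2/C=C(/C)CC/C=C(/CO[Si](C)(C)C(C)(C)C)[C@@H](OCc3ccc(OC)cc3)[C@@H](O[Si](C)(C)C(C)(C)C)[C@@H]12 | intermediate
24 | 11-[(dimethylamino)methyl] derivative of 23 (Mannich base, C11 epimers) | CN(C)CC1C(=O)O[C@@H]2/C=C(/C)CC/C=C(/CO[Si](C)(C)C(C)(C)C)[C@@H](OCc3ccc(OC)cc3)[C@@H](O[Si](C)(C)C(C)(C)C)[C@@H]12 | intermediate (not isolated)
25 | 11-[(trimethylammonio)methyl] derivative of 23, iodide (C11 epimers) | C[N+](C)(C)CC1C(=O)O[C@@H]2/C=C(/C)CC/C=C(/CO[Si](C)(C)C(C)(C)C)[C@@H](OCc3ccc(OC)cc3)[C@@H](O[Si](C)(C)C(C)(C)C)[C@@H]12.[I-] | intermediate (not isolated)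
26 | (1(10)Z,4Z,6R,7S,8S,9R)-8,14-bis[(tert-butyldimethylsilyl)oxy]-9-[(4-methoxybenzyl)oxy]germacra-1(10),4,11(13)-trien-12,6-olide | C=C1C(=O)O[C@@H]2/C=C(/C)CC/C=C(/CO[Si](C)(C)C(C)(C)C)[C@@H](OCc3ccc(OC)cc3)[C@@H](O[Si](C)(C)C(C)(C)C)[C@@H]12 | intermediate
27 | (1(10)Z,4Z,6R,7S,8S,9R)-8,14-bis[(tert-butyldimethylsilyl)oxy]-9-hydroxygermacra-1(10),4,11(13)-trien-12,6-olide | C=C1C(=O)O[C@@H]2/C=C(/C)CC/C=C(/CO[Si](C)(C)C(C)(C)C)[C@@H](O)[C@@H](O[Si](C)(C)C(C)(C)C)[C@@H]12 | intermediate
28 | (1(10)Z,4Z,6R,7S,8S,9R)-9-acetoxy-8,14-bis[(tert-butyldimethylsilyl)oxy]germacra-1(10),4,11(13)-trien-12,6-olide | C=C1C(=O)O[C@@H]2/C=C(/C)CC/C=C(/CO[Si](C)(C)C(C)(C)C)[C@@H](OC(C)=O)[C@@H](O[Si](C)(C)C(C)(C)C)[C@@H]12 | intermediate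
29 | (1(10)Z,4Z,6R,7R,8S,9R)-9-acetoxy-8,14-dihydroxygermacra-1(10),4,11(13)-trien-12,6-olide | C=C1C(=O)O[C@@H]2/C=C(/C)CC/C=C(/CO)[C@@H](OC(C)=O)[C@@H](O)[C@@H]12 | intermediate
30 | (2R)-2-methylbutanoic acid | CC[C@@H](C)C(=O)O | starting material
31 | (1(10)Z,4Z,6R,7R,8S,9R)-9-acetoxy-8-hydroxy-14-{[(2R)-2-methylbutanoyl]oxy}germacra-1(10),4,11(13)-trien-12,6-olide (CNP0005248.2) | C=C1C(=O)O[C@@H]2/C=C(/C)CC/C=C(/COC(=O)[C@H](C)CC)[C@@H](OC(C)=O)[C@@H](O)[C@@H]12 | target

## Step count and least certain steps

Total: 21 steps. Longest linear sequence: 17 steps (1, 2, 3, 4, 6, 9, 11 to 21) from neryl acetate 1.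

**Step 15 (key step).** The effective molarity of a ten-membered allylboration is unknown. Ring closure may lose to intermolecular addition, or to slow decay of the β-acyloxy aldehyde by elimination of the lactone oxygen. Reagent control may also be incomplete: a chair with the C2 chain equatorial, or a boat, would give the E alkene or the syn diol, and the Felkin-type bias of the aldehyde works against the required C8 face. Fallback by known chemistry, setting out from 17: NaBH4 in wet THF should give the hydroxy acetal F1, and Dess–Martin oxidation the aldehyde acetal F2. Under high dilution with CrCl2 and Me3SiI in THF at −30 °C the acetal is ionised to the α-iodo allyl ether and reduced by divalent chromium to a γ-alkoxyallylchromium species. That species should add through C9 to the C8 aldehyde and return to the route at 22. Acrolein-type acetals are known to give anti-diol monoethers in this way, and chromium-mediated allylations are an established means of closing medium and large rings. No C1 stereocentre is involved, so the C8 face is then decided by the ring-forming transition state alone and diastereomers of 22 may have to be separated.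

**Step 12.** Acetal 17 is an open-chain, 2-substituted, trisubstituted alkene, beyond the disubstituted and cycloalkenyl acetals for which the borylation is established. Face selection at C1 may be poor and borylcupration slow, silyloxide might leave from C14 in place of PMB-oxide from C9, and the copper alkoxide may attack or deprotonate next to the imide. Fallback, setting out from 17: catalyst control is given up, the borylation is run with an achiral bisphosphine (Xantphos), and 18 is separated from its C1 epimer F3, a diastereomer because of the lactone and auxiliary centres. F3 would be returned to the route by oxidation of the C–B bond with Me3NO to the hydroxy enol ether F4, which should lose 4-methoxybenzyl alcohol with PPTS in wet acetone and give back enal 14. If silyloxide loss is the problem, the chromium route given for the key step bypasses the boronate altogether.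

**Step 9.** The acrolein 13 is electron-poor and 1,1-disubstituted, so conversion may stall and homodimerisation of 10 may dominate. Fallback, setting out from 10: cross-metathesis with the allylic alcohol 12 in place of 13 should give the allylic alcohol F5 as a mixture of C1=C10 isomers. MnO2 oxidation followed by equilibration (catalytic iodine or an amine) should converge on the thermodynamically favoured E enal 14.

**Step 13.** The lactone may be over-reduced, the branched imide may react slowly, and the secondary allylboronate may suffer protodeboronation in the basic aqueous medium. Fallback, setting out from 18: Cp2Zr(H)Cl, which reduces tertiary amides and N-acyl oxazolidinones to aldehydes, would take the imide directly to aldehyde 20, so that the route is rejoined at 20 without passing through 19.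

**Step 21.** Acylation may occur in part on O8, and acetyl migration from O9 to O8 may precede or follow it. Fallback, setting out from 28: the primary silyl ether alone is cleaved (HF·pyridine buffered with pyridine, 0 °C, monitored) to give the 14-alcohol F6. F6 is esterified with 30 to give F7, and the secondary silyl ether is then removed under the same fluoride conditions to reach 31, so the acylation never faces a free 8-hydroxyl.

## Further compounds

F1 | step 15 | (4R,5R)-5-[(1Z,5E)-6-{bis[(4-methoxybenzyl)oxy]methyl}-7-[(tert-butyldimethylsilyl)oxy]-2-methylhepta-1,5-dien-1-yl]-4-(hydroxymethyl)oxolan-2-one | C1C(=O)O[C@H](/C=C(/C)CC/C=C(\CO[Si](C)(C)C(C)(C)C)C(OCc2ccc(OC)cc2)OCc2ccc(OC)cc2)[C@H]1CO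
F2 | step 15 | (2R,3S)-2-[(1Z,5E)-6-{bis[(4-methoxybenzyl)oxy]methyl}-7-[(tert-butyldimethylsilyl)oxy]-2-methylhepta-1,5-dien-1-yl]-5-oxooxolane-3-carbaldehyde | C1C(=O)O[C@H](/C=C(/C)CC/C=C(\CO[Si](C)(C)C(C)(C)C)C(OCc2ccc(OC)cc2)OCc2ccc(OC)cc2)[C@H]1C=O
F3 | step 12 | C1 epimer of 18, (5S)-boronate | C1C(=O)O[C@H](/C=C(/C)CC[C@H](B2OC(C)(C)C(C)(C)O2)/C(CO[Si](C)(C)C(C)(C)C)=C/OCc2ccc(OC)cc2)[C@H]1C(=O)N3[C@@H](Cc4ccccc4)COC3=O
F4 | step 12 | (4S)-4-benzyl-3-{[(2R,3S)-2-[(1Z,5S,6E)-6-{[(tert-butyldimethylsilyl)oxy]methyl}-5-hydroxy-7-[(4-methoxybenzyl)oxy]-2-methylhepta-1,6-dien-1-yl]-5-oxooxolan-3-yl]carbonyl}-1,3-oxazolidin-2-one | C1C(=O)O[C@H](/C=C(/C)CC[C@H](O)/C(CO[Si](C)(C)C(C)(C)C)=C/OCc2ccc(OC)cc2)[C@H]1C(=O)N3[C@@H](Cc4ccccc4)COC3=O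
F5 | step 9 | (4S)-4-benzyl-3-{[(2R,3S)-2-[(1Z)-7-[(tert-butyldimethylsilyl)oxy]-6-(hydroxymethyl)-2-methylhepta-1,5-dien-1-yl]-5-oxooxolan-3-yl]carbonyl}-1,3-oxazolidin-2-one (C1=C10 isomer mixture) | C1C(=O)O[C@H](/C=C(/C)CCC=C(CO)CO[Si](C)(C)C(C)(C)C)[C@H]1C(=O)N2[C@@H](Cc3ccccc3)COC2=O
F0 | step 13 | none | none
F6 | step 21 | (1(10)Z,4Z,6R,7S,8S,9R)-9-acetoxy-8-[(tert-butyldimethylsilyl)oxy]-14-hydroxygermacra-1(10),4,11(13)-trien-12,6-olide | C=C1C(=O)O[C@@H]2/C=C(/C)CC/C=C(/CO)[C@@H](OC(C)=O)[C@@H](O[Si](C)(C)C(C)(C)C)[C@@H]12
F7 | step 21 | (1(10)Z,4Z,6R,7S,8S,9R)-9-acetoxy-8-[(tert-butyldimethylsilyl)oxy]-14-{[(2R)-2-methylbutanoyl]oxy}germacra-1(10),4,11(13)-trien-12,6-olide | C=C1C(=O)O[C@@H]2/C=C(/C)CC/C=C(/COC(=O)[C@H](C)CC)[C@@H](OC(C)=O)[C@@H](O[Si](C)(C)C(C)(C)C)[C@@H]12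
A1 | alternative 1 | ten-membered saturated trans-lactone with 8-OTBS, 9-OTES and 14-OTBS | C1C(=O)O[C@@H]2/C=C(/C)CC/C=C(/CO[Si](C)(C)C(C)(C)C)[C@@H](O[Si](CC)(CC)CC)[C@@H](O[Si](C)(C)C(C)(C)C)[C@@H]12
A2 | alternative 1 | open-chain Z iodoalkene C6 aldehyde with the C12 methyl ester | I/C=C(/C)CC/C=C(/CO[Si](C)(C)C(C)(C)C)[C@@H](O[Si](CC)(CC)CC)[C@@H](O[Si](C)(C)C(C)(C)C)[C@@H](CC(=O)OC)C=O
A3 | alternative 2 | ten-membered C6 carbinol with the C7 propenyl dioxolane side chain | O[C@@H]1/C=C(/C)CC/C=C(/CO)[C@@H](O[Si](CC)(CC)CC)[C@@H](O[Si](C)(C)C(C)(C)C)[C@H]1C(=C)C2OCCO2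
A4 | alternative 2 | thirteen-membered diallylic ether (O between C6 and C13) | C1/C=C(/C)CC/C=C(/CO)[C@@H](O[Si](CC)(CC)CC)[C@@H](O[Si](C)(C)C(C)(C)C)/C=C(/CO1)C2OCCO2
A5 | alternative 3 | Z,Z-cyclodecadien-9-one fused to the saturated trans-lactone, 8-OPMB, 14-OTBS | C1C(=O)O[C@@H]2/C=C(/C)CC/C=C(/CO[Si](C)(C)C(C)(C)C)C(=O)[C@@H](OCc3ccc(OC)cc3)[C@@H]12
A6 | alternative 3 | angular-methyl cis-decalin lactone with tertiary C9 hydroxyl and C5 mesylate | C1C(=O)O[C@@H]2[C@@H](OS(C)(=O)=O)[C@@]3(C)CCC=C(CO[Si](C)(C)C(C)(C)C)[C@@]3(O)[C@@H](OCc4ccc(OC)cc4)[C@@H]12
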